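The cyclohexane ring C5–C6–C7–C8–C9–C10 carries a vinyl group on C10 and a 3-hydroxyprop-1-en-2-yl group on the neighbouring C5, that is a hexa-1,5-diene C2=C1–C10–C5–C4=C3. Reversing a Cope rearrangement across it leads to a ten-membered (E,Z)-cyclodeca-1,5-diene that already carries the trans-fused α-methylene lactone, the C8 ester and the C15 silyl ether. One thermal [3,3] shift contracts that ring to the cyclohexane, forms the C5–C10 bond and sets both centres, the quaternary one included. The macrocycle comes from a CrCl2-mediated ring-closing allylation of an aldehyde by a (bromomethyl)butenolide.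

Key step: step 18

Remark: carbons are numbered as in germacranes and elemanes: C1–C10 are the ring carbons of the ten-membered precursor (C5–C10 become the cyclohexane), C11, C12 and C13 are the lactone α-carbon, carbonyl carbon and exocyclic CH2, C14 is the methyl on C10 and C15 the CH2O carbon on C4.
Remark: the sense of induction of the ProPhenol ligand in step 8 is assumed as stated there; the antipodal ligand is used if it proves opposite.

Step 1
Reactants: 1 but-3-yn-1-ol
Product: 2 1-[(but-3-yn-1-yloxy)methyl]-4-methoxybenzene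
Conditions: NaH, 4-methoxybenzyl chloride, n-Bu4NI (cat.), THF/DMF, 0 °C to rt
Reagents that add atoms: 4-methoxybenzyl chloride COc1ccc(CCl)cc1
Why: Williamson etherification, in which NaH deprotonates only the hydroxyl group (not the alkyne C–H) and the alkoxide displaces chloride from the benzylic halide.

Step 2
Reactants: 2 1-[(but-3-yn-1-yloxy)methyl]-4-methoxybenzene
Product: 4 (3E)-6-[(4-methoxybenzyl)oxy]-4-methylhex-3-en-1-ol, via alkenylalane 3 (not isolated)
Conditions: AlMe3 (2.5 equiv), Cp2ZrCl2 (0.25 equiv), CH2Cl2, 0 °C to rt; volatiles removed; n-BuLi, THF/hexane, −78 °C; oxirane, −78 °C to rt; dilute aq. HCl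
Reagents that add atoms: trimethylaluminium C[Al](C)C; oxirane C1CO1
Why: zirconium-catalysed Negishi carboalumination adds CH3 and Al syn across the terminal alkyne (CH3 to the internal carbon), which fixes the E geometry of the future C1=C10 bond, and the lithium alanate made with n-BuLi opens oxirane with retention at the alkenyl carbon to add C2 and C3.

Step 3
Reactants: 4 (3E)-6-[(4-methoxybenzyl)oxy]-4-methylhex-3-en-1-ol
Product: 5 1-({[(3E)-6-iodo-3-methylhex-3-en-1-yl]oxy}methyl)-4-methoxybenzene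
Conditions: PPh3, iodine, imidazole, CH2Cl2, 0 °C
Reagents that add atoms: iodine [I][I]
Why: Appel-type iodination, in which the primary alcohol is activated as an oxyphosphonium ion and displaced by iodide (SN2) while the alkene and the PMB ether stay inert.

Step 4
Reactants: 6 but-2-yne-1,4-diol
Product: 7 4-[(tert-butyldiphenylsilyl)oxy]but-2-yn-1-ol
Conditions: NaH (1.0 equiv), THF, 0 °C; tert-butyl(chloro)diphenylsilane (1.0 equiv), rt
Reagents that add atoms: tert-butyl(chloro)diphenylsilane CC(C)(C)[Si](Cl)(c1ccccc1)c1ccccc1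
Why: monosilylation of a symmetrical diol through its monosodium alkoxide, which is silylated faster than it is converted into the dialkoxide.

Step 5
Reactants: 7 4-[(tert-butyldiphenylsilyl)oxy]but-2-yn-1-ol
Product: 9 (2Z)-4-[(tert-butyldiphenylsilyl)oxy]-3-iodobut-2-en-1-ol, via cyclic alkenylalanate 8 (not isolated)
Conditions: NaAlH2(OCH2CH2OCH3)2 (Red-Al, 1.5 equiv), THF, 0 °C; N-iodosuccinimide, −78 °C; aq. work-up
Reagents that add atoms: N-iodosuccinimide O=C1CCC(=O)N1I
Why: hydroxyl-directed trans-hydroalumination of the propargylic alcohol gives a five-membered alkoxy-alkenylalanate with Al on C4 cis to the carbinol carbon C6, and iododealumination with retention gives the Z iodide, so that the later C3 substituent will be cis to C6.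

Step 6
Reactants: 5 1-({[(3E)-6-iodo-3-methylhex-3-en-1-yl]oxy}methyl)-4-methoxybenzene; 9 (2Z)-4-[(tert-butyldiphenylsilyl)oxy]-3-iodobut-2-en-1-ol
Product: 12 (2E,6E)-3-{[(tert-butyldiphenylsilyl)oxy]methyl}-9-[(4-methoxybenzyl)oxy]-7-methylnona-2,6-dien-1-ol, via alkyllithium 10 (not isolated), via borinate ate complex 11 (not isolated)
Conditions: 5, t-BuLi (2.1 equiv), Et2O, −78 °C; B-methoxy-9-BBN, THF, −78 °C to rt; then 9, PdCl2(dppf) (5 mol%), AsPh3, aq. K3PO4, DMF, rt
Reagents that add atoms: none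
Why: B-alkyl Suzuki–Miyaura coupling, in which iodine–lithium exchange and capture by B-methoxy-9-BBN give a borinate that transmetalates to the alkenylpalladium formed from 9, and reductive elimination forms the C3–C4 bond with retention of the alkene geometry in the presence of the free hydroxyl group.

Step 7
Reactants: 12 (2E,6E)-3-{[(tert-butyldiphenylsilyl)oxy]methyl}-9-[(4-methoxybenzyl)oxy]-7-methylnona-2,6-dien-1-ol
Product: 13 (2E,6E)-3-{[(tert-butyldiphenylsilyl)oxy]methyl}-9-[(4-methoxybenzyl)oxy]-7-methylnona-2,6-dienal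
Conditions: MnO2, CH2Cl2, rt
Reagents that add atoms: none
Why: MnO2 oxidises only the allylic alcohol and, being neutral and heterogeneous, should not scramble the geometry of the trisubstituted C4=C5 alkene.

Step 8
Reactants: 13 (2E,6E)-3-{[(tert-butyldiphenylsilyl)oxy]methyl}-9-[(4-methoxybenzyl)oxy]-7-methylnona-2,6-dienal; 14 tert-butyldimethyl(prop-2-yn-1-yloxy)silane
Product: 16 (4R,5E,9E)-1-[(tert-butyldimethylsilyl)oxy]-6-{[(tert-butyldiphenylsilyl)oxy]methyl}-12-[(4-methoxybenzyl)oxy]-10-methyldodeca-5,9-dien-2-yn-4-ol, via alkynylzinc 15 (not isolated)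
Conditions: 14 (3 equiv), Me2Zn (3 equiv), (S,S)-ProPhenol (20 mol%), Ph3PO (40 mol%), toluene, 0 °C; aq. NH4Cl
Reagents that add atoms: none
Why: catalytic enantioselective alkynylation of an enal by an alkynylzinc held in a dinuclear zinc–ProPhenol complex, the (S,S)-ligand being expected to deliver the alkynyl group to the Si face of the aldehyde and so set C6 as R.

Step 9
Reactants: 16 (4R,5E,9E)-1-[(tert-butyldimethylsilyl)oxy]-6-{[(tert-butyldiphenylsilyl)oxy]methyl}-12-[(4-methoxybenzyl)oxy]-10-methyldodeca-5,9-dien-2-yn-4-ol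
Product: 18 (2Z,4R,5E,9E)-1-[(tert-butyldimethylsilyl)oxy]-6-{[(tert-butyldiphenylsilyl)oxy]methyl}-2-iodo-12-[(4-methoxybenzyl)oxy]-10-methyldodeca-2,5,9-trien-4-ol, via cyclic alkenylalanate 17 (not isolated)
Conditions: NaAlH2(OCH2CH2OCH3)2 (Red-Al, 1.5 equiv), THF, 0 °C; N-iodosuccinimide, −78 °C; aq. work-up
Reagents that add atoms: N-iodosuccinimide O=C1CCC(=O)N1I
Why: the C6 alkoxide directs trans-hydroalumination (H to C7, Al to C11 inside a five-membered alanate) and iodination with retention puts iodine on C11 cis to C6, the geometry needed for lactonisation, while the low temperature avoids β-elimination of the silyloxy group.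

Step 10
Reactants: 18 (2Z,4R,5E,9E)-1-[(tert-butyldimethylsilyl)oxy]-6-{[(tert-butyldiphenylsilyl)oxy]methyl}-2-iodo-12-[(4-methoxybenzyl)oxy]-10-methyldodeca-2,5,9-trien-4-ol
Product: 19 (5R)-3-{[(tert-butyldimethylsilyl)oxy]methyl}-5-[(1E,5E)-2-{[(tert-butyldiphenylsilyl)oxy]methyl}-8-[(4-methoxybenzyl)oxy]-6-methylocta-1,5-dien-1-yl]furan-2(5H)-one
Conditions: PdCl2(PPh3)2 (5 mol%), CO (1 atm), K2CO3, THF, 35 °C
Reagents that add atoms: carbon monoxide [C-]#[O+]
Why: palladium-catalysed carbonylative lactonisation, in which oxidative addition of the alkenyl iodide to zerovalent palladium, CO insertion and capture of the acylpalladium by the cis hydroxyl group close the butenolide (the first ring of the skeleton) without touching C6.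

Step 11
Reactants: 19 (5R)-3-{[(tert-butyldimethylsilyl)oxy]methyl}-5-[(1E,5E)-2-{[(tert-butyldiphenylsilyl)oxy]methyl}-8-[(4-methoxybenzyl)oxy]-6-methylocta-1,5-dien-1-yl]furan-2(5H)-one
Product: 20 (5R)-3-(bromomethyl)-5-[(1E,5E)-2-{[(tert-butyldiphenylsilyl)oxy]methyl}-8-[(4-methoxybenzyl)oxy]-6-methylocta-1,5-dien-1-yl]furan-2(5H)-one
Conditions: Ph3PBr2, CH2Cl2, 0 °C to rt
Reagents that add atoms: dibromotriphenylphosphorane BrP(Br)(c1ccccc1)(c1ccccc1)c1ccccc1
Why: direct exchange of a primary allylic silyl ether for bromide by Ph3PBr2 (silyl transfer to bromide, then SN2 on the oxyphosphonium ion), the bulkier TBDPS ether and the PMB ether reacting much more slowly.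

Step 12
Reactants: 20 (5R)-3-(bromomethyl)-5-[(1E,5E)-2-{[(tert-butyldiphenylsilyl)oxy]methyl}-8-[(4-methoxybenzyl)oxy]-6-methylocta-1,5-dien-1-yl]furan-2(5H)-one
Product: 21 (5R)-3-(bromomethyl)-5-[(1E,5E)-2-{[(tert-butyldiphenylsilyl)oxy]methyl}-8-hydroxy-6-methylocta-1,5-dien-1-yl]furan-2(5H)-one
Conditions: DDQ, CH2Cl2/pH 7 buffer, 0 °C
Reagents that add atoms: none
Why: oxidative cleavage of the 4-methoxybenzyl ether by DDQ (hydride abstraction from the electron-rich benzylic position, hydrolysis of the oxocarbenium ion), which should leave the allylic bromide, the silyl ether and the alkenes untouched.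

Step 13
Reactants: 21 (5R)-3-(bromomethyl)-5-[(1E,5E)-2-{[(tert-butyldiphenylsilyl)oxy]methyl}-8-hydroxy-6-methylocta-1,5-dien-1-yl]furan-2(5H)-one
Product: 22 (3E,7E)-8-[(2R)-4-(bromomethyl)-5-oxo-2,5-dihydrofuran-2-yl]-7-{[(tert-butyldiphenylsilyl)oxy]methyl}-3-methylocta-3,7-dienal
Conditions: Dess–Martin periodinane, NaHCO3, CH2Cl2, 0 °C
Reagents that add atoms: none
Why: Dess–Martin oxidation of the primary alcohol to the aldehyde under buffered, non-basic conditions that should avoid migration of the C1=C10 double bond into conjugation.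

Step 14
Reactants: 22 (3E,7E)-8-[(2R)-4-(bromomethyl)-5-oxo-2,5-dihydrofuran-2-yl]-7-{[(tert-butyldiphenylsilyl)oxy]methyl}-3-methylocta-3,7-dienal
Product: 24 (3aR,4S,6E,10E,11aR)-10-{[(tert-butyldiphenylsilyl)oxy]methyl}-4-hydroxy-6-methyl-3-methylidene-3a,4,5,8,9,11a-hexahydrocyclodeca[b]furan-2(3H)-one, via allylchromium 23 (not isolated)
Conditions: CrCl2 (8 equiv), THF, syringe-pump addition to 2 mM, rt
Reagents that add atoms: none
Why: Nozaki–Hiyama–Kishi (Barbier-type) allylation, in which CrCl2 turns the allylic bromide into an allylchromium that adds through its γ-carbon C7 to the C8 aldehyde in a chair-like Zimmerman–Traxler transition state, closing the ten-membered ring and unveiling the exocyclic methylene, with C7 attacked anti to the C6 substituent (trans-fused lactone, 7R) and the aldehyde chain C9 equatorial (anti C7/C8 relation, 8S), while high dilution disfavours oligomers.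

Step 15
Reactants: 25 methyl (2R)-3-hydroxy-2-methylpropanoate
Product: 26 methyl (2R)-3-[(tert-butyldimethylsilyl)oxy]-2-methylpropanoate
Conditions: tert-butyl(chloro)dimethylsilane, imidazole, CH2Cl2, rt
Reagents that add atoms: tert-butyl(chloro)dimethylsilane CC(C)(C)[Si](C)(C)Cl
Why: imidazole-promoted silylation of the primary alcohol, which does not touch the stereocentre next to the ester.

Step 16
Reactants: 26 methyl (2R)-3-[(tert-butyldimethylsilyl)oxy]-2-methylpropanoate
Product: 27 (2R)-3-[(tert-butyldimethylsilyl)oxy]-2-methylpropanoic acid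
Conditions: LiOH, THF/MeOH/H2O, 0 °C to rt; aq. HCl to pH 4
Reagents that add atoms: lithium hydroxide [Li+].[OH-]
Why: saponification of the methyl ester at low temperature, mild enough to avoid epimerisation of the α-centre or β-elimination of the silyloxy group.

Step 17
Reactants: 24 (3aR,4S,6E,10E,11aR)-10-{[(tert-butyldiphenylsilyl)oxy]methyl}-4-hydroxy-6-methyl-3-methylidene-3a,4,5,8,9,11a-hexahydrocyclodeca[b]furan-2(3H)-one; 27 (2R)-3-[(tert-butyldimethylsilyl)oxy]-2-methylpropanoic acid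
Product: 29 (3aR,4S,6E,10E,11aR)-10-{[(tert-butyldiphenylsilyl)oxy]methyl}-6-methyl-3-methylidene-2-oxo-2,3,3a,4,5,8,9,11a-octahydrocyclodeca[b]furan-4-yl (2R)-3-[(tert-butyldimethylsilyl)oxy]-2-methylpropanoate, via mixed anhydride 28 (not isolated)
Conditions: 27, 2,4,6-trichlorobenzoyl chloride, Et3N, THF, rt; then 24, DMAP, toluene, rt
Reagents that add atoms: none
Why: Yamaguchi esterification, in which the acid is activated as the 2,4,6-trichlorobenzoyl mixed anhydride and transferred by DMAP to the hindered secondary C8 alcohol with retention at C8 and at the α-centre of the acid.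

Step 18
Reactants: 29 (3aR,4S,6E,10E,11aR)-10-{[(tert-butyldiphenylsilyl)oxy]methyl}-6-methyl-3-methylidene-2-oxo-2,3,3a,4,5,8,9,11a-octahydrocyclodeca[b]furan-4-yl (2R)-3-[(tert-butyldimethylsilyl)oxy]-2-methylpropanoate
Product: 30 (3aR,4S,6R,7R,7aR)-7-(3-{[tert-butyl(diphenyl)silyl]oxy}prop-1-en-2-yl)-6-ethenyl-6-methyl-3-methylidene-2-oxooctahydro-1-benzofuran-4-yl (2R)-3-{[tert-butyl(dimethyl)silyl]oxy}-2-methylpropanoate
Conditions: degassed toluene, BHT (5 mol%), sealed tube, 170 °C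
Reagents that add atoms: none
Why: Thermal concerted [3,3]-sigmatropic (Cope) rearrangement through a chair-like six-centre transition state in which C2–C3 breaks as C5–C10 forms; the closest known reaction type is the germacrane-to-elemane rearrangement of cyclodeca-1,5-dienes, and release of the strain of the (E,Z)-cyclodecadiene should pull the equilibrium to the cyclohexane. The six-membered ring C5–C6–C7–C8–C9–C10 is closed by transannular C5–C10 bond formation inside the ten-membered ring (ring contraction from ten to six atoms), after the lactone ring is in place. C10 is controlled by the ring-trans C1=C10 geometry (C9 equatorial and C14 axial in the chair) and C5 by the ring-cis C4=C5 geometry (C6 axial, H equatorial), which together place the new vinyl group and the C4 propenyl group cis on the cyclohexane. The face is fixed by the trans-fused lactone, whose C6–O and C7–C11 bonds can only be diequatorial on the forming cyclohexane chair, so that the C5 substituent ends trans to the C6 oxygen and the C8 ester stays equatorial. The selectivity needed is chair over boat and one of the two chair topologies, secured by the alkene geometries set in steps 2 and 5 and by the lactone lock; BHT and degassing guard the α-methylene lactone.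

Step 19
Reactants: 30 (3aR,4S,6R,7R,7aR)-7-(3-{[tert-butyl(diphenyl)silyl]oxy}prop-1-en-2-yl)-6-ethenyl-6-methyl-3-methylidene-2-oxooctahydro-1-benzofuran-4-yl (2R)-3-{[tert-butyl(dimethyl)silyl]oxy}-2-methylpropanoate
Product: 31 (3aR,4S,6R,7R,7aR)-6-ethenyl-7-(3-hydroxyprop-1-en-2-yl)-6-methyl-3-methylidene-2-oxooctahydro-1-benzofuran-4-yl (2R)-3-hydroxy-2-methylpropanoate
Conditions: HF·pyridine, pyridine, THF, 0 °C to rt
Reagents that add atoms: none
Why: fluoride-mediated cleavage of both silyl ethers with buffered HF·pyridine, acidic enough to spare the ester, the α-methylene lactone and the 1,5-diene and to avoid acyl migration.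

Compound list

1 | but-3-yn-1-ol | C#CCCO | starting material
2 | 1-[(but-3-yn-1-yloxy)methyl]-4-methoxybenzene | C#CCCOCc1ccc(OC)cc1 | intermediate
3 | dimethyl[(1E)-4-[(4-methoxybenzyl)oxy]-2-methylbut-1-en-1-yl]alane (formed in the flask) | C[Al](C)/C=C(\C)CCOCc1ccc(OC)cc1 | intermediate
4 | (3E)-6-[(4-methoxybenzyl)oxy]-4-methylhex-3-en-1-ol | OCC/C=C(\C)CCOCc1ccc(OC)cc1 | intermediate
5 | 1-({[(3E)-6-iodo-3-methylhex-3-en-1-yl]oxy}methyl)-4-methoxybenzene | ICC/C=C(\C)CCOCc1ccc(OC)cc1 | intermediate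
6 | but-2-yne-1,4-diol | OCC#CCO | starting material
7 | 4-[(tert-butyldiphenylsilyl)oxy]but-2-yn-1-ol | OCC#CCO[Si](c1ccccc1)(c1ccccc1)C(C)(C)C | intermediate
8 | sodium 2,2-bis(2-methoxyethoxy)-3-{[(tert-butyldiphenylsilyl)oxy]methyl}-2,5-dihydro-1,2-oxaluminol-2-uide (cyclic alkenylalanate, formed in the flask) | [Na+].COCCO[Al-]1(OCCOC)OCC=C1CO[Si](c1ccccc1)(c1ccccc1)C(C)(C)C | intermediate
9 | (2Z)-4-[(tert-butyldiphenylsilyl)oxy]-3-iodobut-2-en-1-ol | OC/C=C(\I)CO[Si](c1ccccc1)(c1ccccc1)C(C)(C)C | intermediate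
10 | [(3E)-6-[(4-methoxybenzyl)oxy]-4-methylhex-3-en-1-yl]lithium (formed in the flask) | [Li]CC/C=C(\C)CCOCc1ccc(OC)cc1 | intermediate
11 | lithium 9-methoxy-9-[(3E)-6-[(4-methoxybenzyl)oxy]-4-methylhex-3-en-1-yl]-9-boranuidabicyclo[3.3.1]nonane (formed in the flask) | [Li+].CO[B-]1(CC/C=C(\C)CCOCc2ccc(OC)cc2)C2CCCC1CCC2 | intermediate
12 | (2E,6E)-3-{[(tert-butyldiphenylsilyl)oxy]methyl}-9-[(4-methoxybenzyl)oxy]-7-methylnona-2,6-dien-1-ol | OC/C=C(/CO[Si](c1ccccc1)(c1ccccc1)C(C)(C)C)CC/C=C(\C)CCOCc1ccc(OC)cc1 | intermediate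
13 | (2E,6E)-3-{[(tert-butyldiphenylsilyl)oxy]methyl}-9-[(4-methoxybenzyl)oxy]-7-methylnona-2,6-dienal | O=C/C=C(/CO[Si](c1ccccc1)(c1ccccc1)C(C)(C)C)CC/C=C(\C)CCOCc1ccc(OC)cc1 | intermediate
14 | tert-butyldimethyl(prop-2-yn-1-yloxy)silane | C#CCO[Si](C)(C)C(C)(C)C | starting material
15 | {3-[(tert-butyldimethylsilyl)oxy]prop-1-yn-1-yl}(methyl)zinc (formed in the flask) | C[Zn]C#CCO[Si](C)(C)C(C)(C)C | intermediate
16 | (4R,5E,9E)-1-[(tert-butyldimethylsilyl)oxy]-6-{[(tert-butyldiphenylsilyl)oxy]methyl}-12-[(4-methoxybenzyl)oxy]-10-methyldodeca-5,9-dien-2-yn-4-ol | O[C@@H](C#CCO[Si](C)(C)C(C)(C)C)/C=C(/CO[Si](c1ccccc1)(c1ccccc1)C(C)(C)C)CC/C=C(\C)CCOCc1ccc(OC)cc1 | intermediate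
17 | sodium cyclic alkenylalanate of 16 (2,5-dihydro-1,2-oxaluminol-2-uide, ring oxygen on C6, Al on C11, two 2-methoxyethoxy groups on Al, formed in the flask) | [Na+].COCCO[Al-]1(OCCOC)O[C@@H](C=C1CO[Si](C)(C)C(C)(C)C)/C=C(/CO[Si](c1ccccc1)(c1ccccc1)C(C)(C)C)CC/C=C(\C)CCOCc1ccc(OC)cc1 | intermediate
18 | (2Z,4R,5E,9E)-1-[(tert-butyldimethylsilyl)oxy]-6-{[(tert-butyldiphenylsilyl)oxy]methyl}-2-iodo-12-[(4-methoxybenzyl)oxy]-10-methyldodeca-2,5,9-trien-4-ol | O[C@@H](/C=C(\I)CO[Si](C)(C)C(C)(C)C)/C=C(/CO[Si](c1ccccc1)(c1ccccc1)C(C)(C)C)CC/C=C(\C)CCOCc1ccc(OC)cc1 | intermediate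
19 | (5R)-3-{[(tert-butyldimethylsilyl)oxy]methyl}-5-[(1E,5E)-2-{[(tert-butyldiphenylsilyl)oxy]methyl}-8-[(4-methoxybenzyl)oxy]-6-methylocta-1,5-dien-1-yl]furan-2(5H)-one | O=C1O[C@@H](C=C1CO[Si](C)(C)C(C)(C)C)/C=C(/CO[Si](c2ccccc2)(c2ccccc2)C(C)(C)C)CC/C=C(\C)CCOCc2ccc(OC)cc2 | intermediate
20 | (5R)-3-(bromomethyl)-5-[(1E,5E)-2-{[(tert-butyldiphenylsilyl)oxy]methyl}-8-[(4-methoxybenzyl)oxy]-6-methylocta-1,5-dien-1-yl]furan-2(5H)-one | O=C1O[C@@H](C=C1CBr)/C=C(/CO[Si](c2ccccc2)(c2ccccc2)C(C)(C)C)CC/C=C(\C)CCOCc2ccc(OC)cc2 | intermediate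
21 | (5R)-3-(bromomethyl)-5-[(1E,5E)-2-{[(tert-butyldiphenylsilyl)oxy]methyl}-8-hydroxy-6-methylocta-1,5-dien-1-yl]furan-2(5H)-one | O=C1O[C@@H](C=C1CBr)/C=C(/CO[Si](c2ccccc2)(c2ccccc2)C(C)(C)C)CC/C=C(\C)CCO | intermediate
22 | (3E,7E)-8-[(2R)-4-(bromomethyl)-5-oxo-2,5-dihydrofuran-2-yl]-7-{[(tert-butyldiphenylsilyl)oxy]methyl}-3-methylocta-3,7-dienal | O=C1O[C@@H](C=C1CBr)/C=C(/CO[Si](c2ccccc2)(c2ccccc2)C(C)(C)C)CC/C=C(\C)CC=O | intermediate
23 | dichloro{[(5R)-5-[(1E,5E)-2-{[(tert-butyldiphenylsilyl)oxy]methyl}-6-methyl-8-oxoocta-1,5-dien-1-yl]-2-oxo-2,5-dihydrofuran-3-yl]methyl}chromium (allylchromium, trivalent chromium, formed in the flask) | O=C1O[C@@H](C=C1C[Cr](Cl)Cl)/C=C(/CO[Si](c2ccccc2)(c2ccccc2)C(C)(C)C)CC/C=C(\C)CC=O | intermediate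
24 | (3aR,4S,6E,10E,11aR)-10-{[(tert-butyldiphenylsilyl)oxy]methyl}-4-hydroxy-6-methyl-3-methylidene-3a,4,5,8,9,11a-hexahydrocyclodeca[b]furan-2(3H)-one | C/C1=C\CC/C(CO[Si](c3ccccc3)(c3ccccc3)C(C)(C)C)=C\[C@H]2OC(=O)C(=C)[C@@H]2[C@@H](O)C1 | intermediate
25 | methyl (2R)-3-hydroxy-2-methylpropanoate | COC(=O)[C@H](C)CO | starting material
26 | methyl (2R)-3-[(tert-butyldimethylsilyl)oxy]-2-methylpropanoate | COC(=O)[C@H](C)CO[Si](C)(C)C(C)(C)C | intermediate
27 | (2R)-3-[(tert-butyldimethylsilyl)oxy]-2-methylpropanoic acid | OC(=O)[C@H](C)CO[Si](C)(C)C(C)(C)C | intermediate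
28 | (2R)-3-[(tert-butyldimethylsilyl)oxy]-2-methylpropanoic 2,4,6-trichlorobenzoic anhydride (formed in the flask) | O=C(OC(=O)[C@H](C)CO[Si](C)(C)C(C)(C)C)c1c(Cl)cc(Cl)cc1Cl | intermediate
29 | (3aR,4S,6E,10E,11aR)-10-{[(tert-butyldiphenylsilyl)oxy]methyl}-6-methyl-3-methylidene-2-oxo-2,3,3a,4,5,8,9,11a-octahydrocyclodeca[b]furan-4-yl (2R)-3-[(tert-butyldimethylsilyl)oxy]-2-methylpropanoate | C/C1=C\CC/C(CO[Si](c3ccccc3)(c3ccccc3)C(C)(C)C)=C\[C@H]2OC(=O)C(=C)[C@@H]2[C@@H](OC(=O)[C@H](C)CO[Si](C)(C)C(C)(C)C)C1 | intermediate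
30 | (3aR,4S,6R,7R,7aR)-7-(3-{[tert-butyl(diphenyl)silyl]oxy}prop-1-en-2-yl)-6-ethenyl-6-methyl-3-methylidene-2-oxooctahydro-1-benzofuran-4-yl (2R)-3-{[tert-butyl(dimethyl)silyl]oxy}-2-methylpropanoate | C=C[C@@]1(C)C[C@H](OC(=O)[C@H](C)CO[Si](C)(C)C(C)(C)C)[C@H]2C(=C)C(=O)O[C@@H]2[C@H]1C(=C)CO[Si](c3ccccc3)(c3ccccc3)C(C)(C)C | intermediate
31 | (3aR,4S,6R,7R,7aR)-6-ethenyl-7-(3-hydroxyprop-1-en-2-yl)-6-methyl-3-methylidene-2-oxooctahydro-1-benzofuran-4-yl (2R)-3-hydroxy-2-methylpropanoate | C=C[C@@]1(C)C[C@H](OC(=O)[C@H](C)CO)[C@H]2C(=C)C(=O)O[C@@H]2[C@H]1C(=C)CO | target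

Total step count: 19.
Longest linear sequence: 15 steps (steps 1, 2, 3, 6 to 14, 17, 18, 19).

Steps most likely to fail

1. Step 14, the macrocyclic allylation. What may go wrong is addition to the wrong face of the C8 aldehyde, because the tether of the forming ten-membered ring can override the equatorial preference of the chair transition state, alongside competing oligomerisation. The fallback sets out from 22: if the ring closure delivers mainly the C8 epimer, (3aR,4R,6E,10E,11aR)-10-{[(tert-butyldiphenylsilyl)oxy]methyl}-4-hydroxy-6-methyl-3-methylidene-3a,4,5,8,9,11a-hexahydrocyclodeca[b]furan-2(3H)-one F1, this alcohol is esterified with acid 27 under Mitsunobu conditions (PPh3, diisopropyl azodicarboxylate, toluene, 0 °C). Inversion at C8 then gives the 8S ester, and the route is rejoined at 29.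

2. Step 18, the Cope rearrangement. What may go wrong is radical oligomerisation or ene-type degradation through the exocyclic methylene of the lactone at the temperature needed, before the rearrangement is complete. The fallback sets out from 29 and masks the methylene for the thermolysis. Conjugate addition of thiophenol (PhSH, Et3N cat., THF, rt) should give the 13-(phenylsulfanyl)-11,13-dihydro derivative of 29 F2 as both C11 epimers, either of which serves. Thermolysis (toluene, 170 °C) should give the rearranged phenyl sulfide F3 through the same chair transition state. Oxidation (NaIO4, MeOH/H2O, 0 °C) gives the sulfoxide F4, and syn-elimination (toluene, CaCO3, 110 °C) restores the exocyclic methylene and rejoins the route at 30.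

3. Step 8, the enantioselective alkynylation. What may go wrong is erosion of enantiofacial control, because the uncatalysed addition of the alkynylzinc can compete with the ligand-bound pathway for this hindered β,β-disubstituted enal. The fallback sets out from 16 of insufficient enantiomeric purity: oxidation (MnO2, CH2Cl2, rt) gives the cross-conjugated ynone (5E,9E)-1-[(tert-butyldimethylsilyl)oxy]-6-{[(tert-butyldiphenylsilyl)oxy]methyl}-12-[(4-methoxybenzyl)oxy]-10-methyldodeca-5,9-dien-2-yn-4-one F5. Midland reduction with (R)-Alpine-borane (B-isopinocampheyl-9-BBN from (+)-α-pinene, neat or THF, rt), in which the alkynyl group acts as the small substituent, should return the 4R alcohol, and the route is rejoined at 16.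

Further compounds

F1 | step 14 | (3aR,4R,6E,10E,11aR)-10-{[(tert-butyldiphenylsilyl)oxy]methyl}-4-hydroxy-6-methyl-3-methylidene-3a,4,5,8,9,11a-hexahydrocyclodeca[b]furan-2(3H)-one (C8 epimer of 24) | C/C1=C\CC/C(CO[Si](c3ccccc3)(c3ccccc3)C(C)(C)C)=C\[C@H]2OC(=O)C(=C)[C@@H]2[C@H](O)C1
F2 | step 18 | (3aR,4S,6E,10E,11aR)-10-{[(tert-butyldiphenylsilyl)oxy]methyl}-6-methyl-2-oxo-3-[(phenylsulfanyl)methyl]-2,3,3a,4,5,8,9,11a-octahydrocyclodeca[b]furan-4-yl (2R)-3-[(tert-butyldimethylsilyl)oxy]-2-methylpropanoate (both C3 epimers, C3 being C11 in germacrane numbering) | C/C1=C\CC/C(CO[Si](c3ccccc3)(c3ccccc3)C(C)(C)C)=C\[C@H]2OC(=O)C(CSc3ccccc3)[C@@H]2[C@@H](OC(=O)[C@H](C)CO[Si](C)(C)C(C)(C)C)C1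
F3 | step 18 | (3aR,4S,6R,7R,7aR)-7-(3-{[tert-butyl(diphenyl)silyl]oxy}prop-1-en-2-yl)-6-ethenyl-6-methyl-2-oxo-3-[(phenylsulfanyl)methyl]octahydro-1-benzofuran-4-yl (2R)-3-{[tert-butyl(dimethyl)silyl]oxy}-2-methylpropanoate (both C3 epimers) | C=C[C@@]1(C)C[C@H](OC(=O)[C@H](C)CO[Si](C)(C)C(C)(C)C)[C@H]2C(CSc3ccccc3)C(=O)O[C@@H]2[C@H]1C(=C)CO[Si](c3ccccc3)(c3ccccc3)C(C)(C)C
F4 | step 18 | (3aR,4S,6R,7R,7aR)-7-(3-{[tert-butyl(diphenyl)silyl]oxy}prop-1-en-2-yl)-6-ethenyl-6-methyl-2-oxo-3-[(phenylsulfinyl)methyl]octahydro-1-benzofuran-4-yl (2R)-3-{[tert-butyl(dimethyl)silyl]oxy}-2-methylpropanoate (epimers at C3 and at sulfur) | C=C[C@@]1(C)C[C@H](OC(=O)[C@H](C)CO[Si](C)(C)C(C)(C)C)[C@H]2C(CS(=O)c3ccccc3)C(=O)O[C@@H]2[C@H]1C(=C)CO[Si](c3ccccc3)(c3ccccc3)C(C)(C)C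
F5 | step 8 | (5E,9E)-1-[(tert-butyldimethylsilyl)oxy]-6-{[(tert-butyldiphenylsilyl)oxy]methyl}-12-[(4-methoxybenzyl)oxy]-10-methyldodeca-5,9-dien-2-yn-4-one | O=C(C#CCO[Si](C)(C)C(C)(C)C)/C=C(/CO[Si](c1ccccc1)(c1ccccc1)C(C)(C)C)CC/C=C(\C)CCOCc1ccc(OC)cc1
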